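**Retrosynthetic overview**

1. The target is disconnected at the C5–propenyl bond: a last-step Suzuki–Miyaura coupling of the 5-bromo-2,3-dihydrobenzofuran with an (E)-propenyl boronate.
2. The bromo-dihydrobenzofuran is disconnected into an ortho-quinone diazide (4-bromo-6-diazo-3-methoxycyclohexadienone) and (E)-isoelemicin. A Rh-carbene cyclopropanation gives a spiro[2.5]octadienone, and its three-membered ring (C3a, C3, C2) is enlarged in the same flask by C7a and O1 to the five-membered ring (O1, C2, C3, C3a, C7a) in a Cloke–Wilson ring expansion; both stereocentres are set here.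
3. Enabling feature: O1 sits on C7a directly beside C3a, so a diazo group on C3a next to the C7a carbonyl places the carbene carbon 1,3 to the oxygen. The six-membered ring C3a–C4–C5–C6–C7–C7a becomes aromatic when the spiro C3a–C2 bond breaks, and the 3,4,5-trimethoxyphenyl group on C2 stabilises the cation there. A bromine at C5 holds the place of the propenyl group.
4. The quinone diazide comes from the aminophenol, the nitrophenol and 4-bromo-3-methoxyphenol; (E)-isoelemicin comes from 5-bromo-1,2,3-trimethoxybenzene and the same propenyl boronate.
5. Ring order: both benzene rings are bought; the cyclopropane and then the dihydrofuran are formed in the key step.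

Key step: step 5

Assumption: the sense of induction of the dirhodium catalyst in the key step cannot be derived with certainty by analogy, so the route is written with Rh2(S-TCPTTL)4 and the mirror-image catalyst Rh2(R-TCPTTL)4 is to be used if the first run leads into the (2S,3S) series; the spiro intermediate is drawn as the epimer with the aryl group on the carbonyl side, and the other spiro epimer would converge on the same product.

**Step 1**
Reactants: 1 5-bromo-1,2,3-trimethoxybenzene; 2 4,4,5,5-tetramethyl-2-[(E)-prop-1-enyl]-1,3,2-dioxaborolane ((E)-propenylboronic acid pinacol ester)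
Product: 3 1,2,3-trimethoxy-5-[(E)-prop-1-enyl]benzene ((E)-isoelemicin)
Conditions: Pd(dppf)Cl2 (2 mol %), K3PO4, dioxane/H2O (5:1), 80 °C
Reagents that add atoms: none
Why: Suzuki–Miyaura coupling of an unhindered aryl bromide with an alkenyl boronate proceeds with retention of the E geometry, so the alkene partner for the key step should be obtained as a single isomer.

**Step 2**
Reactants: 4 4-bromo-3-methoxyphenol
Product: 5 4-bromo-5-methoxy-2-nitrophenol
Conditions: 65% HNO3 (1.05 equiv), AcOH, 5–10 °C
Reagents that add atoms: nitric acid, O[N+](=O)[O-]
Why: Electrophilic aromatic nitration should go to the position ortho to OH and para to OMe, because the position para to OH is blocked by bromine and the position between the two oxygen substituents is crowded.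

**Step 3**
Reactants: 5 4-bromo-5-methoxy-2-nitrophenol
Product: 6 2-amino-4-bromo-5-methoxyphenol
Conditions: H2 (1 atm), 5% Pt(S)/C, EtOAc, rt; used at once under argon
Reagents that add atoms: none
Why: Catalytic hydrogenation of the nitro group over sulfided platinum is the standard way to reduce a nitroarene without hydrogenolysis of an aryl C–Br bond.

**Step 4**
Reactants: 6 2-amino-4-bromo-5-methoxyphenol
Product: 7 4-bromo-6-diazo-3-methoxycyclohexa-2,4-dien-1-one (ortho-quinone diazide, the inner salt 4-bromo-2-diazonio-5-methoxyphenolate)
Conditions: isoamyl nitrite (1.2 equiv), Cl3CCO2H (5 mol %), THF, 0 °C, dark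
Reagents that add atoms: isoamyl nitrite, CC(C)CCON=O
Why: Aprotic diazotisation with an alkyl nitrite (the conditions that turn anthranilic acid into its diazonium carboxylate inner salt) should give the diazonium ion, which loses the phenolic proton to form the neutral ortho-quinone diazide.

**Step 5**
Reactants: 7 4-bromo-6-diazo-3-methoxycyclohexa-2,4-dien-1-one; 3 (E)-isoelemicin
Product: 9 (2R,3R)-5-bromo-6-methoxy-3-methyl-2-(3,4,5-trimethoxyphenyl)-2,3-dihydro-1-benzofuran, via spirocyclopropyl dienone 8 (not isolated)
Conditions: Rh2(S-TCPTTL)4 (1 mol %), 3 (1.5 equiv), CH2Cl2, 0 °C → rt, slow addition of 7, dark; then 40 °C (cat. Sc(OTf)3 if 8 persists)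
Reagents that add atoms: none
Why: Proposed new method: Rh(II) should extrude N2 from 7 to give an electrophilic quinoid carbene at the future C3a, which adds to the E-alkene of 3 by an asynchronous [2+1] closure (first bond to the methyl-bearing carbon, positive charge developing on the aryl-bearing carbon) to form the cyclopropane of 8; 8 is a donor–acceptor cyclopropyl ketone and should open by heterolysis of the spiro C3a–C2 bond and reclose by attack of the C7a oxygen on the benzylic C2 (a 5-exo-trig type closure), so that the three-membered ring C3a/C3/C2 is enlarged by C7a and O1 to the dihydrofuran in a Cloke–Wilson ring expansion driven by aromatisation of the six-membered ring. The closest known reaction types are the Rh(II)-catalysed cyclopropanation of alkenes with para-quinone diazides, which stops at isolable spiro[2.5]octadienones, the Rh(II)-catalysed formal [3+2] annulation of cyclic 2-diazo-1,3-diones and 1,2-naphthoquinone diazides with electron-rich alkenes, and the Cloke–Wilson rearrangement of aryl-substituted cyclopropyl ketones; not yet shown is the enantioselective cascade with a monocyclic ortho-quinone diazide and a 1,2-disubstituted propenylarene. C3 is set in the cyclopropanation by the chiral carboxylate ligands, which select the alkene face, and it is not touched in the expansion because only the bond from C3a to C2 breaks. C2 is set in the reclosure trans to the C3 methyl group: aryl and methyl are already trans in 8 (E-alkene, stereospecific addition), front-side collapse of the phenoxide/benzyl cation pair retains this, and the trans ring is also the less strained one, so both spiro epimers of 8 converge on 9. The step needs regioselectivity for O–C2 over O–C3 bonding (secured by the 3,4,5-trimethoxyphenyl donor, which directs cleavage to the benzylic bond), chemoselectivity for the propenyl double bond over the methoxyarene C–H bonds and over a second alkene (secured by the nucleophilicity of the styrene-type alkene and by bromine standing in for the propenyl group of the target on 7), and enantioselectivity (catalyst control).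

**Step 6**
Reactants: 9 (2R,3R)-5-bromo-6-methoxy-3-methyl-2-(3,4,5-trimethoxyphenyl)-2,3-dihydro-1-benzofuran; 2 (E)-propenylboronic acid pinacol ester
Product: 10 (2R,3R)-6-methoxy-3-methyl-5-[(E)-prop-1-enyl]-2-(3,4,5-trimethoxyphenyl)-2,3-dihydro-1-benzofuran (CNP0122299.1)
Conditions: Pd(OAc)2 (3 mol %), SPhos (6 mol %), K3PO4, toluene/H2O (10:1), 80 °C
Reagents that add atoms: none
Why: Suzuki–Miyaura coupling with a biarylphosphine ligand suited to the electron-rich ortho-methoxy aryl bromide should transfer the propenyl group with retention of E geometry under mildly basic conditions that leave the C2 and C3 stereocentres untouched.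

**Compound list**

1 | 5-bromo-1,2,3-trimethoxybenzene | COc1cc(Br)cc(OC)c1OC | starting material
2 | 4,4,5,5-tetramethyl-2-[(E)-prop-1-enyl]-1,3,2-dioxaborolane ((E)-propenylboronic acid pinacol ester) | C/C=C/B1OC(C)(C)C(C)(C)O1 | starting material
3 | 1,2,3-trimethoxy-5-[(E)-prop-1-enyl]benzene ((E)-isoelemicin) | C/C=C/c1cc(OC)c(OC)c(OC)c1 | intermediate
4 | 4-bromo-3-methoxyphenol | COc1cc(O)ccc1Br | starting material
5 | 4-bromo-5-methoxy-2-nitrophenol | COc1cc(O)c(cc1Br)[N+](=O)[O-] | intermediate
6 | 2-amino-4-bromo-5-methoxyphenol | COc1cc(O)c(N)cc1Br | intermediate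
7 | 4-bromo-6-diazo-3-methoxycyclohexa-2,4-dien-1-one (ortho-quinone diazide) | COC1=CC(=O)C(=[N+]=[N-])C=C1Br | intermediate
8 | (1S,2R,3R)-7-bromo-6-methoxy-1-methyl-2-(3,4,5-trimethoxyphenyl)spiro[2.5]octa-5,7-dien-4-one (aryl and methyl trans on the cyclopropane, aryl on the side of the carbonyl group) | O=C1C=C(OC)C(Br)=C[C@]12[C@@H](C)[C@@H]2c1cc(OC)c(OC)c(OC)c1 | intermediate
9 | (2R,3R)-5-bromo-6-methoxy-3-methyl-2-(3,4,5-trimethoxyphenyl)-2,3-dihydro-1-benzofuran (2,3-trans) | Brc1cc2c(cc1OC)O[C@@H](c1cc(OC)c(OC)c(OC)c1)[C@@H]2C | intermediate
10 | (2R,3R)-6-methoxy-3-methyl-5-[(E)-prop-1-enyl]-2-(3,4,5-trimethoxyphenyl)-2,3-dihydro-1-benzofuran (2,3-trans) | C/C=C/c1cc2c(cc1OC)O[C@@H](c1cc(OC)c(OC)c(OC)c1)[C@@H]2C | target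

**Totals**

Total step count: 6. Longest linear sequence: 5 steps (steps 2–6, from 4-bromo-3-methoxyphenol); step 1 is a one-step side branch.

**Steps most likely to fail**

1. Step 5 (Proposed new method). What may go wrong: insufficient facial selectivity in the carbene transfer to the internal alkene, carbene dimerisation, or attack of the carbene on the electron-rich arene instead of the alkene. The fallback uses known Lewis-acid quinone–propenylarene chemistry; it sets out from 3 and comes back to the route at 10. Compound 3 and commercial 2-methoxy-1,4-benzoquinone would be combined with a chiral Ti(IV)–TADDOLate (TiCl4/Ti(OiPr)4, the TADDOL enantiomer that leads to the 7S series, CH2Cl2, −78 °C) in a formal [2+2] cycloaddition. This should give the cyclobutane (1S,6R,7S,8S)-3-methoxy-7-methyl-8-(3,4,5-trimethoxyphenyl)bicyclo[4.2.0]oct-3-ene-2,5-dione F1 (cis ring fusion, aryl endo, methyl trans to aryl). Acid (TsOH or TiCl4, CH2Cl2, −78 → 0 °C) should then cleave the cyclobutane bond to the benzylic carbon and reclose it on the neighbouring carbonyl oxygen with aromatisation. This enlarges the four-membered ring to the dihydrofuran, although one cyclobutane carbon is exchanged for C7a and O1, so it is a looser ring enlargement than the main route. The product would be the phenol (2R,3R)-6-methoxy-3-methyl-2-(3,4,5-trimethoxyphenyl)-2,3-dihydro-1-benzofuran-5-ol F2. Triflation (Tf2O, pyridine, CH2Cl2, 0 °C) would give (2R,3R)-6-methoxy-3-methyl-2-(3,4,5-trimethoxyphenyl)-2,3-dihydro-1-benzofuran-5-yl trifluoromethanesulfonate F3, which is coupled with 2 under the conditions of step 6 to give 10.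

2. Step 4. What may go wrong: air oxidation of the electron-rich aminophenol before diazotisation is complete, and loss of nitrogen from the diazide by light or heat during isolation. The fallback sets out from 4 and comes back at 7. Direct diazo transfer to the phenolate (2-azido-1,3-dimethylimidazolinium chloride or tosyl azide, Et3N, MeCN, 0 °C, dark) is a known route to ortho-quinone diazides from naphthols and resorcinol-type phenols. It should place the diazo group ortho to the oxygen and para to the methoxy group, and it makes steps 2–4 unnecessary; no new compound is formed on the way.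

3. Step 2. What may go wrong: oxidation of the electron-rich phenol to quinoid material, and ipso attack at the bromine-bearing carbon with loss of bromine. The fallback sets out from 4 and comes back at 6. Azo coupling of the phenolate with benzenediazonium chloride (aq. NaOH, 0 °C) at the free ortho position para to OMe would give 4-bromo-5-methoxy-2-[(E)-phenyldiazenyl]phenol F4. Reductive cleavage of the N=N bond (Na2S2O4, EtOH/H2O, 60 °C) would then give 6 directly, without nitric acid and without hydrogenation.

**Further compounds**

F1 | step 5 | (1S,6R,7S,8S)-3-methoxy-7-methyl-8-(3,4,5-trimethoxyphenyl)bicyclo[4.2.0]oct-3-ene-2,5-dione | COC1=CC(=O)[C@@H]2[C@@H](C)[C@H](c3cc(OC)c(OC)c(OC)c3)[C@@H]2C1=O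
F2 | step 5 | (2R,3R)-6-methoxy-3-methyl-2-(3,4,5-trimethoxyphenyl)-2,3-dihydro-1-benzofuran-5-ol | Oc1cc2c(cc1OC)O[C@@H](c1cc(OC)c(OC)c(OC)c1)[C@@H]2C
F3 | step 5 | (2R,3R)-6-methoxy-3-methyl-2-(3,4,5-trimethoxyphenyl)-2,3-dihydro-1-benzofuran-5-yl trifluoromethanesulfonate | O=S(=O)(Oc1cc2c(cc1OC)O[C@@H](c1cc(OC)c(OC)c(OC)c1)[C@@H]2C)C(F)(F)F
F0 | step 4 | none | none
F4 | step 2 | 4-bromo-5-methoxy-2-[(E)-phenyldiazenyl]phenol | COc1cc(O)c(cc1Br)/N=N/c1ccccc1
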